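Its constants are assumed, and the outcome is calculated.

Compare two clocks in this flask first: dissolution refills partner with a half-life of 0.575 min, while the product step at saturation takes intermediate B with a half-life of 110 min, far longer.

    partner + intermediate B ⇌ product (K1 = 4.1 L mol⁻¹, k1 = 0.00106 L mol⁻¹ s⁻¹)
    substrate + partner ⇌ intermediate A (K2 = 96.0 L mol⁻¹, k2 = 9.01 × 10⁻⁴ L mol⁻¹ s⁻¹)
    solid reagent ⇌ partner, rate k3*(cs3 - [partner]) while solid is left; crystals form when [partner] > cs3 (cs3 = 0.099 M, k3 = 0.0201 s⁻¹)
    substrate + partner → intermediate B (k4 = 0.0270 L mol⁻¹ s⁻¹)

substrate 0.41 M; solid reagent 3.00 equiv; time 40 min

- solid, in amounts per volume of the solution: solid reagent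
- at the start none of the solid reagent is in solution
- run time (flask): 40 min

* product at 40 min, in percent of the substrate charged
* concentration of partner in solution at 40 min, in percent of saturation

So freeze partner for the product step, and check the solid first: at two partner per substrate, if the whole charge became product, the substrate's forms and the solution together claim at most 0.919 M of partner, less than the 1.23 M charged.

Define the frozen ratio: product over intermediate B at equilibrium of the product step, with partner held at saturation, 0.406. The step then becomes pseudo-first-order, approaching a ceiling, the frozen ratio over one plus itself, after any lag:

share = ceiling × (1 − exp(−rate × (time − lag)))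

Solve the fast extreme: substrate turns into intermediate B at once, and partner stands at saturation from the start.

ceiling 28.9%, rate 0.02181 min⁻¹, share 16.8%

Solve the slow extreme: partner stays where dissolution just feeds the full substrate charge, 0.0638 M, and substrate waits out its lifetime at that level.

lag 9.67 min, ceiling 20.7%, rate 0.01957 min⁻¹, share 9.29%

I expect the real flask to start near the slow extreme and move toward the fast one as substrate falls, so my estimate is the midpoint, 13.0%. Set dissolution against the net draw of the product step at that share, with the rest of the substrate charge counted as intermediate B, and I reckon partner at 98.8% of saturation.

The forecast gives product at 13% and partner at 98.5% of saturation, the second on the ground that “the partner drain is small compared with dissolution”.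

The simulation gives product at 13.0% and partner at 98.7% of saturation.

This flask has not come to rest at 40.0 min: product over intermediate B reads 0.155, below the frozen ratio of 0.406. The longer run of the same flask shows what remained to change. At 400 min, product has climbed to 28.1% and intermediate B has fallen to 69.3%, a ratio of 0.405.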